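**Retrosynthetic overview**

- Feature: the ketone carbon C1 and the chain carbons C2–C4 next to the phloroglucinol ring are read as the four ring carbons of a 1-arylcyclobutan-1-ol, with C1 as the carbinol carbon. Opening that ring unmasks the ketone and releases C4 as a metal-bound carbon.
- Aryl–C1 bond: 1,3,5-trimethoxybenzene 1 and cyclobutanone 2 give, through aryllithium 3, cyclobutanol 4.
- C5–C11 arm: (5-bromopentyl)benzene 5 is ethynylated to alkyne 6, which through alkenylzirconium 7 gives the (E)-alkenyl bromide 8.
- Key disconnection C4–C5: 4 and 8 are joined by palladium-catalysed ring-opening alkenylation to enone 9. Hydrogenation (10) and O-demethylation then give target 11.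
- No ring is formed at any stage; both arenes are bought in, and the only ring event is the opening of the cyclobutane.

Key step: step 4

Remark: the target has no stereocentre. The chain is numbered C1 (carbonyl) to C11 (benzylic CH2). 11-Phenylundecanoic acid and 1,3,5-tris(benzyloxy)benzene, used only in fallbacks, are assumed to be purchasable.

**Route**

Step 1
Reactants: 1 1,3,5-trimethoxybenzene; 2 cyclobutanone
Product: 4 1-(2,4,6-trimethoxyphenyl)cyclobutan-1-ol, via 2,4,6-trimethoxyphenyllithium 3 (not isolated)
Conditions: n-BuLi, TMEDA, THF, 0 °C to rt; then 2, −78 to 0 °C; pH 7 buffer quench; chromatography on Et3N-deactivated silica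
Reagents that add atoms: none
Why: Directed ortho-lithiation of 1 at a position flanked by two methoxy groups gives 3, which should add 1,2 to the strained, electrophilic carbonyl of cyclobutanone (organolithium addition to a ketone); the carbinol carbon carries two identical ring arms, so no stereocentre arises, and the acid-labile tertiary benzylic alcohol is kept away from acid.

Step 2
Reactants: 5 (5-bromopentyl)benzene
Product: 6 hept-6-yn-1-ylbenzene
Conditions: LiC≡CH·H2NCH2CH2NH2, DMSO, 10 °C to rt
Reagents that add atoms: lithium acetylide ethylenediamine complex, [Li]C#C.NCCN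
Why: SN2 alkylation of lithium acetylide by an unhindered primary bromide in a dipolar aprotic solvent (acetylide alkylation), where substitution should outrun elimination and the terminal alkyne is obtained directly.

Step 3
Reactants: 6 hept-6-yn-1-ylbenzene
Product: 8 (E)-(7-bromohept-6-en-1-yl)benzene, via chlorobis(cyclopentadienyl)[(E)-7-phenylhept-1-enyl]zirconium 7 (not isolated)
Conditions: Cp2Zr(H)Cl, CH2Cl2, rt, dark; then NBS, 0 °C
Reagents that add atoms: N-bromosuccinimide (NBS), O=C1CCC(=O)N1Br
Why: Hydrozirconation with Cp2Zr(H)Cl adds Zr–H syn across the terminal alkyne with zirconium at the unhindered terminus, and bromodezirconation with NBS proceeds with retention, so the (E)-1-bromoalkene should result (hydrozirconation–halogenation).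

Step 4
Reactants: 4 1-(2,4,6-trimethoxyphenyl)cyclobutan-1-ol; 8 (E)-(7-bromohept-6-en-1-yl)benzene
Product: 9 (E)-11-phenyl-1-(2,4,6-trimethoxyphenyl)undec-5-en-1-one
Conditions: Pd(OAc)2 (5 mol %), rac-BINAP (10 mol %), Cs2CO3, toluene, 100 °C, argon
Reagents that add atoms: none
Why: Zerovalent palladium generated from Pd(OAc)2 and BINAP adds oxidatively to the C–Br bond of 8 with retention of the alkene geometry, and the caesium alkoxide of 4 displaces bromide to give an alkenylpalladium tert-alkoxide of divalent palladium. β-Carbon elimination then cleaves a ring C–C bond at the carbinol carbon, which turns that carbon into the ketone C1 and leaves C4 as a primary alkyl ligand, and C(sp3)–C(sp2) reductive elimination forges C4–C5 and returns zerovalent palladium. The closest known reaction type is the palladium-catalysed ring-opening arylation and alkenylation of tertiary cyclobutanols with organic bromides under Pd(OAc)2/BINAP/Cs2CO3, the alkenyl bromide partner being the less used variant. No ring closes (one opens) and no stereocentre is created; the (E) geometry of 8 should carry over, though it is erased in step 5 in any case. The step needs chemoselective cleavage of the strained ring bond in preference to the exocyclic aryl–carbinol bond, which the release of cyclobutane strain secures, and needs no regiocontrol because the two ring bonds at the carbinol carbon are equivalent. It also needs reductive elimination to outpace β-hydride elimination from the primary alkylpalladium, which the chelating bisphosphine favours, while the absence of a carbinol hydrogen rules out oxidation of the alcohol.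

Step 5
Reactants: 9 (E)-11-phenyl-1-(2,4,6-trimethoxyphenyl)undec-5-en-1-one
Product: 10 11-phenyl-1-(2,4,6-trimethoxyphenyl)undecan-1-one
Conditions: H2 (1 atm), 10% Pd/C, EtOAc, rt
Reagents that add atoms: none
Why: Heterogeneous catalytic hydrogenation should saturate the isolated disubstituted C5=C6 alkene at balloon pressure, conditions under which the hindered aryl ketone, the aryl methyl ethers and both arenes are expected to stay untouched.

Step 6
Reactants: 10 11-phenyl-1-(2,4,6-trimethoxyphenyl)undecan-1-one
Product: 11 11-phenyl-1-(2,4,6-trihydroxyphenyl)undecan-1-one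
Conditions: BBr3 (excess), CH2Cl2, −78 °C to rt; then MeOH, H2O, 0 °C
Reagents that add atoms: none
Why: Lewis acid-mediated aryl methyl ether cleavage, in which BBr3 coordinates each ether oxygen and bromide removes the methyl group in an SN2 sense (the two ortho ethers assisted by chelation to the carbonyl), and aqueous work-up hydrolyses the aryl borates to the free acylphloroglucinol.

**Compound list**

1 | 1,3,5-trimethoxybenzene | COc1cc(OC)cc(OC)c1 | starting material
2 | cyclobutanone | O=C1CCC1 | starting material
3 | 2,4,6-trimethoxyphenyllithium | [Li]c1c(OC)cc(OC)cc1OC | intermediate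
4 | 1-(2,4,6-trimethoxyphenyl)cyclobutan-1-ol | COc1cc(OC)c(C2(O)CCC2)c(OC)c1 | intermediate
5 | (5-bromopentyl)benzene | BrCCCCCc1ccccc1 | starting material
6 | hept-6-yn-1-ylbenzene | C#CCCCCCc1ccccc1 | intermediate
7 | chlorobis(cyclopentadienyl)[(E)-7-phenylhept-1-enyl]zirconium | [cH-]1cccc1.[cH-]1cccc1.Cl[Zr+2]/C=C/CCCCCc1ccccc1 | intermediate
8 | (E)-(7-bromohept-6-en-1-yl)benzene | Br/C=C/CCCCCc1ccccc1 | intermediate
9 | (E)-11-phenyl-1-(2,4,6-trimethoxyphenyl)undec-5-en-1-one | COc1cc(OC)c(C(=O)CCC/C=C/CCCCCc2ccccc2)c(OC)c1 | intermediate
10 | 11-phenyl-1-(2,4,6-trimethoxyphenyl)undecan-1-one | COc1cc(OC)c(C(=O)CCCCCCCCCCc2ccccc2)c(OC)c1 | intermediate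
11 | 11-phenyl-1-(2,4,6-trihydroxyphenyl)undecan-1-one | O=C(CCCCCCCCCCc1ccccc1)c1c(O)cc(O)cc1O | target

**Step count**

Total steps: 6. Longest linear sequence: 5 steps (steps 2, 3, 4, 5, 6 from compound 5).

**Steps most likely to fail**

1. Step 4. Several processes could divert the coupling:
   - β-Hydride elimination from the primary alkylpalladium intermediate may outrun reductive elimination, diverting material to a chain-unsaturated ketone and a reduced alkene.
   - The crowded, electron-rich aryl group may be expelled by β-aryl elimination instead of ring opening.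
   - Alkoxide binding at the hindered carbinol may be slow.

   Fallback: the route sets out again from 1. Commercial 11-phenylundecanoic acid is converted with (COCl)2 and catalytic DMF in CH2Cl2 into 11-phenylundecanoyl chloride F1. Friedel–Crafts acylation of 1 with this chloride (AlCl3, CH2Cl2, 0 °C, short contact time) at one of its three equivalent ring positions should give the saturated ketone directly. The fallback rejoins the route at 10, and step 6 follows.

2. Step 6. Cleavage of the para methyl ether, which has no chelation assistance, may stall at a partly methylated stage. Prolonged Lewis acid exposure may also cause protodeacylation of the very electron-rich ring.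

   Fallback: the methyl ethers are replaced by benzyl ethers, setting out from 2 and 8, so that the last step is a neutral hydrogenolysis:
   - Commercial 1,3,5-tris(benzyloxy)benzene is brominated with NBS (CH2Cl2, 0 °C) to 2-bromo-1,3,5-tris(benzyloxy)benzene F2.
   - Bromine–lithium exchange (n-BuLi, THF, −78 °C) gives 2,4,6-tris(benzyloxy)phenyllithium F3.
   - Addition to 2 gives 1-[2,4,6-tris(benzyloxy)phenyl]cyclobutan-1-ol F4.
   - Ring-opening alkenylation with 8 under the step 4 conditions gives (E)-11-phenyl-1-[2,4,6-tris(benzyloxy)phenyl]undec-5-en-1-one F5.
   - Hydrogenation (H2, Pd/C, EtOAc/MeOH) should saturate the alkene and cleave the three benzyl ethers in one operation.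

   The fallback rejoins the route at 11.

3. Step 3. Hydrozirconation may be incomplete or may run twice, and protodemetalation by adventitious moisture may compete. These would leave terminal alkene or saturated contaminants that are hard to separate from 8 and that carry no handle for the coupling.

   Fallback: the route sets out from 6 and 4 and drops the alkenyl halide. Bromination of the terminal alkyne (NBS, catalytic AgNO3, acetone, rt) gives (7-bromohept-6-yn-1-yl)benzene F6. The known bromoalkyne variant of the cyclobutanol ring-opening coupling (Pd(OAc)2, phosphine ligand, Cs2CO3, toluene, heat) with 4 should give 11-phenyl-1-(2,4,6-trimethoxyphenyl)undec-5-yn-1-one F7. Exhaustive hydrogenation of the alkyne (H2, Pd/C, EtOAc) rejoins the route at 10.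

**Further compounds**

F1 | step 4 | 11-phenylundecanoyl chloride | O=C(Cl)CCCCCCCCCCc1ccccc1
F2 | step 6 | 2-bromo-1,3,5-tris(benzyloxy)benzene | Brc1c(OCc2ccccc2)cc(OCc2ccccc2)cc1OCc1ccccc1
F3 | step 6 | 2,4,6-tris(benzyloxy)phenyllithium | [Li]c1c(OCc2ccccc2)cc(OCc2ccccc2)cc1OCc1ccccc1
F4 | step 6 | 1-[2,4,6-tris(benzyloxy)phenyl]cyclobutan-1-ol | OC1(CCC1)c1c(OCc2ccccc2)cc(OCc2ccccc2)cc1OCc1ccccc1
F5 | step 6 | (E)-11-phenyl-1-[2,4,6-tris(benzyloxy)phenyl]undec-5-en-1-one | O=C(CCC/C=C/CCCCCc1ccccc1)c1c(OCc2ccccc2)cc(OCc2ccccc2)cc1OCc1ccccc1
F6 | step 3 | (7-bromohept-6-yn-1-yl)benzene | BrC#CCCCCCc1ccccc1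
F7 | step 3 | 11-phenyl-1-(2,4,6-trimethoxyphenyl)undec-5-yn-1-one | COc1cc(OC)c(C(=O)CCCC#CCCCCCc2ccccc2)c(OC)c1
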